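Take the fraction of the charge as your unit, because it removes the concentration: at 25.0 min the runs at 0.54 M, 0.76 M and 1.2 M read 23.7%, 23.5% and 23.1%.

| setting | beta | eta | gamma | Monday's | Wednesday's | Thursday's |
|---|---|---|---|---|---|---|
| starting material | 0.54 M | 0.76 M | 1.2 M | 0.54 M | 0.54 M | 0.54 M |
| remark | run made earlier | run made earlier | run made earlier | a closed flask charged with all of it at once and left for 40 min | one stirred flow tank at steady state, fed with the mixture as stated, mean residence time 400 min | one stirred flow tank at steady state, fed with the mixture as stated, mean residence time 40 min |
| time |  |  |  | 40 min |  |  |

- beta (time / min: target / %): 1.33: 0.7; 4.00: 2.0; 6.00: 3.3; 10.0: 7.5; 15.0: 13.1; 20.0: 18.7; 25.0: 23.7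
- eta (time / min: target / %): 3.00: 1.3; 6.00: 3.8; 10.0: 8.1; 15.0: 13.7; 20.0: 18.8; 25.0: 23.5
- gamma (time / min: target / %): 3.00: 1.3; 6.00: 3.4; 10.0: 7.8; 15.0: 12.9; 20.0: 18.8; 25.0: 23.1

(each reading ± 0.3 percentage points)

1. order of the set-ups by the amount of target at the outlet or at the end, in percent of the starting material put in, highest first (Monday's / Wednesday's / Thursday's)
2. amount of target at the outlet or at the end, in percent of the starting material put in, Monday's
3. amount of target at the outlet or at the end, in percent of the starting material put in, Wednesday's
4. amount of target at the outlet or at the end, in percent of the starting material put in, Thursday's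

- the stated concentrations are those of everything mixed, before any reaction; amounts are the same in each set-up
- the earlier runs were read with a standard deviation of 0.3 percentage points
- the earlier runs were made in a closed, stirred flask

Use plain first order as the zero of the scale. Define the plateau constant, the share of the charge not yet turned into target that becomes target per minute once the slow start is over. Read it from the beta run between 10.0 min and 25.0 min: 0.0128 /min. Extrapolating that line back gives a lag of 3.93 min.

For Monday's flask, subtract the lag from the time, which gives 37.1%. For each tank, take the yardstick kτ/(1+kτ) without the lag, which gives 83.7% for Wednesday's and 33.9% for Thursday's.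

The forecast, holding that “the kinetics are effectively first order in starting material”, gives 36.3%, 82% and 31.5% in the order Wednesday's > Monday's > Thursday's, each slightly below these figures. The flasks give 37.2% on Monday's, 74.4% on Wednesday's and 30.3% on Thursday's, in the order Wednesday's > Monday's > Thursday's.

    starting material → intermediate A (k = 0.484 /min)
    starting material ⇌ intermediate B (K = 0.480, k = 0.0799 /min)
    intermediate B → target (k = 0.0456 /min)
    intermediate A → intermediate C (k = 0.0159 /min)
    intermediate C → target (k = 0.225 /min)
    target ⇌ isomer of the product (K = 0.118, k = 0.0722 /min)
    intermediate B → decomposed reagent (k = 0.0427 /min)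

Hold Wednesday's tank against its yardstick: it falls 9.3 percentage points short, in part because target passes to isomer of the product and back, and without that pair of steps the same tank gives 83.1%. Wednesday's tank owes its target mainly to the step from intermediate C to target: without that step it gives 2.46%. Thursday's tank, with 33.9% as its yardstick, gives 30.3%, and 54.6% of its charge stands as intermediate A at the outlet.

All runs are calculated for an exercise; scatter was added.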